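**Plan**
1. Retrosynthetic cuts (2-benzoxepine numbering of the right half):
   - (i) the ester O–CH2 bond at C9, giving acid 30 and spiro-epoxide 17;
   - (ii) in the oxepinone, the C4=C5 alkene (ring-closing metathesis) and O2–C3 (carboxylate alkylation);
   - (iii) the carbon branches on C9a and C5a, which are the two halves of a temporary cyclobutane;
   - (iv) C8, which is taken out of the carbocycle, so cyclohexanone 8 comes from cyclopentanone 6.
2. Enabling feature: in the carbocycle C5a–C6–C7–C8–C9–C9a, the oxygenated C9 derives from a ketone. That ketone has the bare C8H2–C7H2 unit on one side and the methine C9a on the other, so a cyclopentanone lacking C8 can take up one CH2 regioselectively.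
3. Right half, forward: cyclopentenone + allene gives the cyclobutane, then the isopropyl group is added, the five-membered ring becomes six-membered, the spiro-epoxide is formed, the cyclobutane is cleaved to acid and aldehyde, and the seven-membered lactone is closed.
4. Left half, forward: enyne metathesis, endo Diels–Alder (cyclohexene), acetyl to isopropyl, bromo-Wittig/Stille side chain. The halves are joined by carboxylate opening of the epoxide, and the last step frees the acid.
5. Stereochemistry: C4 of commercial (R)-1 steers the photocycloaddition (C5a, C9a). The cup-shaped bicycle steers the cuprate (C6) and the ylide (C9). In the left half the endo rule gives cis, a chiral oxazaborolidinium catalyst sets the absolute sense, and the alkene geometry comes from the Z-selective bromo-ylide with retention in the Stille coupling.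

Key step: step 4

Assumption: the (R)-diphenylprolinol-derived oxazaborolidinium ion in step 13 is taken to shield the enone face that leads to the enantiomer of 22; should the sense be opposite, the (S)-derived catalyst is used.
Assumption: 13 is drawn as the open oxo acid, although it may rest as its five-membered lactol, which reacts through the open form.

Step 1
Reactants: 1 (R)-4-(tert-butyldimethylsilyloxy)cyclopent-2-en-1-one; 2 propa-1,2-diene (allene)
Product: 3 (1R,4R,5R)-4-(tert-butyldimethylsilyloxy)-7-methylidenebicyclo[3.2.0]heptan-2-one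
Conditions: hν (medium-pressure Hg lamp, Pyrex), excess 2, CH2Cl2, −78 °C
Reagents that add atoms: none
Why: Enone–allene [2+2] photocycloaddition; the head-to-head orientation usual for allene places the methylidene carbon next to C1, a five-membered enone can only give the cis-fused cyclobutane, and allene should add anti to the C4 silyloxy group, which sets C1 and C5.

Step 2
Reactants: 3 photoadduct
Product: 4 (1R,5S)-7-methylidenebicyclo[3.2.0]hept-3-en-2-one
Conditions: DBU, CH2Cl2, 0 °C to rt
Reagents that add atoms: none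
Why: E1cB β-elimination of silanolate from a β-silyloxy ketone; the two ring-fusion centres are locked cis and carry the chirality of 1 onward.

Step 3
Reactants: 4 bicyclic enone
Product: 6 (1R,4S,5S)-4-isopropyl-7-methylidenebicyclo[3.2.0]heptan-2-one, via silyl enol ether 5 (not isolated)
Conditions: iPrMgCl, CuBr·SMe2 (20 mol %), TMSCl, THF, −78 °C; then 1 M HCl, 0 °C
Reagents that add atoms: isopropylmagnesium chloride CC(C)[Mg]Cl; chlorotrimethylsilane C[Si](C)(C)Cl (stays in 5 only)
Why: Copper-catalysed, TMSCl-accelerated conjugate addition; the reagent should enter C4 on the convex face, anti to cyclobutane carbon C6 on the neighbouring C5, which sets the isopropyl centre trans to the cyclobutane.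

Step 4
Reactants: 6 cyclopentanone
Product: 8 (1R,5S,6S)-5-isopropyl-8-methylidenebicyclo[4.2.0]octan-2-one, via beta-keto silane 7 (not isolated)
Conditions: TMSCHN2, Sc(OTf)3 (10 mol %), toluene, −78 to −20 °C; then 1 M HCl, THF, 0 °C
Reagents that add atoms: (trimethylsilyl)diazomethane C[Si](C)(C)C=[N+]=[N-]
Why: Sc(OTf)3 activates the C2 carbonyl, the carbon of TMSCHN2 adds from the convex face, and the β-oxido diazonium ion loses N2 while the antiperiplanar C3 methylene shifts to the new carbon, giving β-keto silane 7 and, after protodesilylation, 8. The closest known reaction type is the Lewis-acid-promoted diazoalkane homologation of cycloalkanones (Büchner–Curtius–Schlotterbeck, Tiffeneau–Demjanov type), documented for cyclopentanone to cyclohexanone. No ring is closed: the five-membered carbocycle is enlarged to the six-membered one by a 1,2-shift that inserts the future C8 between C9 and C7 (target numbering), while the cyclobutane stays as it is. No lasting stereocentre is made (the silyl-bearing carbon ends as CH2), and C1, C5 and C6 of 8 are carried over unchanged because none of them is the migrating carbon or the terminus. The step needs migration of the CH2 rather than of the ring-fusion methine C1, and one insertion only; in this reaction class the less substituted carbon migrates, the bulky silyl group lies away from the cyclobutane side in the adduct, and the hindered α-silyl ketone 7 should not take up a second diazoalkane. This one-carbon edit is what allows three of the four stereocentres of the carbocycle to be set on a rigid bicyclo[3.2.0]heptane made from a commercial chiral cyclopentenone.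

Step 5
Reactants: 8 cyclohexanone
Product: 9 (1R,2R,5S,6S)-5-isopropyl-8-methylidenespiro[bicyclo[4.2.0]octane-2,2'-oxirane]
Conditions: Me3SI, NaH, DMSO/THF, 0 °C
Reagents that add atoms: trimethylsulfonium iodide C[S+](C)C.[I-]
Why: Corey–Chaykovsky epoxidation; the small sulfonium ylide should attack axially on the face opposite the axial C1–C8 bond of the cis-fused cyclobutane, so the new CH2 is axial and the oxygen equatorial, which sets the future C9, and C1 cannot epimerise because only the cis fusion is viable.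

Step 6
Reactants: 9 spiro-epoxide
Product: 10 (1S,2R,5S,6S)-5-isopropylspiro[bicyclo[4.2.0]octane-2,2'-oxiran]-8-one
Conditions: O3, CH2Cl2, −78 °C; then Me2S
Reagents that add atoms: ozone [O-][O+]=O
Why: Ozonolysis of the only alkene gives the cyclobutanone whose carbonyl carbon sits on the future C9a; the epoxide is inert to ozone.

Step 7
Reactants: 10 cyclobutanone
Product: 11 {[(1S,2R,5S,6R)-5-isopropylspiro[bicyclo[4.2.0]oct-7-ene-2,2'-oxiran]-8-yl]oxy}trimethylsilane
Conditions: LDA, TMSCl (internal quench), THF, −78 °C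
Reagents that add atoms: chlorotrimethylsilane C[Si](C)(C)Cl
Why: Kinetic enolate silylation; the base should remove a proton from the open C7 methylene rather than the hindered ring-fusion C1–H, and immediate silylation at low temperature forestalls β-elimination of the epoxide oxygen.

Step 8
Reactants: 11 silyloxycyclobutene
Product: 13 (3R,4S,5S,6S)-5-formyl-6-isopropyl-1-oxaspiro[2.5]octane-4-carboxylic acid, via silyl ester 12 (not isolated)
Conditions: O3, CH2Cl2, −78 °C; then Me2S; aqueous work-up
Reagents that add atoms: ozone [O-][O+]=O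
Why: Ozonolysis of a silyl enol ether removes the temporary ring and gives the two cis branches already differentiated, acid on the future C9a and aldehyde on C5a; the equatorial formyl group has no drive to epimerise.

Step 9
Reactants: 13 oxo acid
Product: 14 (3R,4S,5S,6S)-5-ethenyl-6-isopropyl-1-oxaspiro[2.5]octane-4-carboxylic acid
Conditions: Ph3PCH3Br, KN(SiMe3)2 (excess), THF, 0 °C to rt; then aq. citric acid
Reagents that add atoms: methyltriphenylphosphonium bromide C[P+](c1ccccc1)(c1ccccc1)c1ccccc1.[Br-]
Why: Wittig methylenation of an aldehyde (or its lactol) in the presence of a carboxylate, as practised on lactols; the epoxide is not attacked at this temperature.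

Step 10
Reactants: 14 vinyl acid; 15 tert-butyl 2-(bromomethyl)prop-2-enoate
Product: 16 2-(tert-butoxycarbonyl)prop-2-en-1-yl (3R,4S,5S,6S)-5-ethenyl-6-isopropyl-1-oxaspiro[2.5]octane-4-carboxylate
Conditions: Cs2CO3, DMF, 0 °C to rt
Reagents that add atoms: none
Why: O-alkylation of a caesium carboxylate by a reactive allylic bromide (SN2 and SN2' give the same ester), much faster than any attack on the epoxide and without touching C4.

Step 11
Reactants: 16 diene ester
Product: 17 tert-butyl (5aR,6S,9R,9aS)-6-isopropyl-1-oxo-3,5a,6,7,8,9a-hexahydro-1H-spiro[2-benzoxepine-9,2'-oxirane]-4-carboxylate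
Conditions: second-generation Hoveyda–Grubbs catalyst (10 mol %), toluene (2 mM), 80 °C
Reagents that add atoms: none
Why: Ring-closing metathesis starting at the vinyl group and closing onto the 1,1-disubstituted acrylate; the cis arrangement on the cyclohexane brings the alkenes together and the seven-membered ring enforces the required alkene geometry.

Step 12
Reactants: 18 tert-butyl(diphenyl)(prop-2-yn-1-yloxy)silane; 19 (allyloxy)(tert-butyl)dimethylsilane
Product: 20 (E)-5-(tert-butyldimethylsilyloxy)-2-[(tert-butyldiphenylsilyloxy)methyl]penta-1,3-diene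
Conditions: second-generation Grubbs catalyst (5 mol %), excess 19, CH2Cl2, reflux
Reagents that add atoms: none
Why: Cross enyne metathesis of a terminal alkyne and a terminal alkene gives the 1,3-disubstituted butadiene, mainly E, and only the E isomer can reach the s-cis form needed next.

Step 13
Reactants: 20 diene; 21 but-3-en-2-one
Product: 22 1-{(1S,2R)-2-[(tert-butyldimethylsilyloxy)methyl]-4-[(tert-butyldiphenylsilyloxy)methyl]cyclohex-3-en-1-yl}ethan-1-one (cis)
Conditions: (R)-3,3-diphenyl-1-(o-tolyl)tetrahydropyrrolo[1,2-c][1,3,2]oxazaborole·HNTf2 (20 mol %), CH2Cl2, −78 to −40 °C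
Reagents that add atoms: none
Why: Catalytic enantioselective Diels–Alder reaction; both diene substituents direct to the same regioisomer (ortho and para rules), the endo transition state sets acetyl and silyloxymethyl cis, and the chiral cation sets the absolute sense of both centres.

Step 14
Reactants: 22 methyl ketone
Product: 23 tert-butyl({(1R,6S)-3-[(tert-butyldiphenylsilyloxy)methyl]-6-(prop-1-en-2-yl)cyclohex-2-en-1-yl}methoxy)dimethylsilane
Conditions: Cp2TiMe2, toluene, 70 °C
Reagents that add atoms: dimethyltitanocene C[Ti+2]C.c1cc[cH-]c1.c1cc[cH-]c1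
Why: Petasis methylenation is non-basic, so the epimerisable cis centre next to the ketone should be kept.

Step 15
Reactants: 23 isopropenyl compound
Product: 24 tert-butyl({(1S,6R)-3-[(tert-butyldiphenylsilyloxy)methyl]-6-isopropylcyclohex-2-en-1-yl}methoxy)dimethylsilane
Conditions: H2 (1 atm), RhCl(PPh3)3 (5 mol %), benzene, rt
Reagents that add atoms: none
Why: Homogeneous hydrogenation with RhCl(PPh3)3 reduces the 1,1-disubstituted alkene far faster than the trisubstituted ring alkene, as in the carvone series.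

Step 16
Reactants: 24 bis-silyl ether
Product: 25 {(1S,6R)-3-[(tert-butyldiphenylsilyloxy)methyl]-6-isopropylcyclohex-2-en-1-yl}methanol
Conditions: camphorsulfonic acid (10 mol %), MeOH/CH2Cl2, 0 °C
Reagents that add atoms: none
Why: Acid-catalysed methanolysis removes a primary TBS ether much faster than a primary TBDPS ether.

Step 17
Reactants: 25 primary alcohol
Product: 26 (1S,6R)-3-[(tert-butyldiphenylsilyloxy)methyl]-6-isopropylcyclohex-2-ene-1-carbaldehyde
Conditions: Dess–Martin periodinane, CH2Cl2, 0 °C; used at once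
Reagents that add atoms: none
Why: Dess–Martin oxidation is near neutral and fast, which limits epimerisation or conjugation of the cis β,γ-unsaturated aldehyde.

Step 18
Reactants: 26 aldehyde
Product: 27 methyl (Z)-2-bromo-3-{(1S,6R)-3-[(tert-butyldiphenylsilyloxy)methyl]-6-isopropylcyclohex-2-en-1-yl}prop-2-enoate
Conditions: Ph3P=CHCO2Me, NBS, CH2Cl2, −20 °C; then 26, rt
Reagents that add atoms: methyl (triphenylphosphoranylidene)acetate COC(=O)C=P(c1ccccc1)(c1ccccc1)c1ccccc1; N-bromosuccinimide O=C1CCC(=O)N1Br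
Why: Wittig reaction of the stabilised bromo-ylide under neutral conditions should place the ring carbon trans to the ester and cis to bromine, the geometry the side chain needs.

Step 19
Reactants: 27 bromoenoate
Product: 28 methyl (E)-3-{(1S,6R)-3-[(tert-butyldiphenylsilyloxy)methyl]-6-isopropylcyclohex-2-en-1-yl}-2-(hydroxymethyl)prop-2-enoate
Conditions: Bu3SnCH2OH, Pd(PPh3)4 (10 mol %), toluene, 90 °C
Reagents that add atoms: (tributylstannyl)methanol OC[Sn](CCCC)(CCCC)CCCC
Why: Migita–Kosugi–Stille hydroxymethylation of an alkenyl bromide proceeds with retention, so CH2OH takes the place of bromine cis to the ring.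

Step 20
Reactants: 28 silyl ether
Product: 29 methyl (E)-2-(hydroxymethyl)-3-[(1S,6R)-3-(hydroxymethyl)-6-isopropylcyclohex-2-en-1-yl]prop-2-enoate
Conditions: HF·pyridine, THF/pyridine, 0 °C to rt
Reagents that add atoms: none
Why: Buffered fluoride cleavage of the TBDPS ether leaves the enoate and the allylic alcohols untouched.

Step 21
Reactants: 29 diol ester
Product: 30 (E)-2-(hydroxymethyl)-3-[(1S,6R)-3-(hydroxymethyl)-6-isopropylcyclohex-2-en-1-yl]prop-2-enoic acid
Conditions: LiOH, THF/H2O, rt; then 1 M HCl to pH 3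
Reagents that add atoms: lithium hydroxide [Li+].[OH-]
Why: Saponification of the methyl enoate; the ring centre is only vinylogously acidic and should be stable to aqueous hydroxide at room temperature.

Step 22
Reactants: 17 epoxy lactone; 30 dihydroxy acid
Product: 31 tert-butyl ester of the target (C4 carboxyl protected, all hydroxyl groups free)
Conditions: Cs2CO3 (0.2 equiv), DMF, 60 °C
Reagents that add atoms: none
Why: Base-catalysed opening of a 2,2-disubstituted epoxide by a carboxylate occurs by SN2 at the CH2 carbon, so the configuration at C9 is kept, the tertiary alcohol is released, and the neutral hydroxyl groups of 30 stay spectators.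

Step 23
Reactants: 31 tert-butyl ester
Product: 33 target CNP0361406.7, via persilylated ester 32 (not isolated)
Conditions: TMSOTf, 2,6-lutidine, CH2Cl2, 0 °C; then aq. citric acid, THF, rt
Reagents that add atoms: trimethylsilyl trifluoromethanesulfonate C[Si](C)(C)OS(=O)(=O)C(F)(F)F (stays in 32 only)
Why: Silyl-triflate-mediated cleavage of a tert-butyl ester under buffered conditions masks the three alcohols as TMS ethers while isobutene leaves, and mild aqueous acid then frees acid and alcohols without harming lactone, ester or allylic positions.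

**Compound list**
1 | (R)-4-(tert-butyldimethylsilyloxy)cyclopent-2-en-1-one | O=C1C=C[C@H](O[Si](C)(C)C(C)(C)C)C1 | starting material
2 | propa-1,2-diene | C=C=C | starting material
3 | (1R,4R,5R)-4-(tert-butyldimethylsilyloxy)-7-methylidenebicyclo[3.2.0]heptan-2-one | O=C1C[C@@H](O[Si](C)(C)C(C)(C)C)[C@@H]2CC(=C)[C@H]12 | intermediate
4 | (1R,5S)-7-methylidenebicyclo[3.2.0]hept-3-en-2-one | O=C1C=C[C@@H]2CC(=C)[C@H]12 | intermediate
5 | trimethylsilyl enol ether of 6 (C2=C3) | C[Si](C)(C)OC1=C[C@@H](C(C)C)[C@@H]2CC(=C)[C@H]12 | intermediate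
6 | (1R,4S,5S)-4-isopropyl-7-methylidenebicyclo[3.2.0]heptan-2-one | O=C1C[C@@H](C(C)C)[C@@H]2CC(=C)[C@H]12 | intermediate
7 | (1R,5S,6S)-5-isopropyl-8-methylidene-3-(trimethylsilyl)bicyclo[4.2.0]octan-2-one (C3 epimers) | O=C1C([Si](C)(C)C)C[C@@H](C(C)C)[C@@H]2CC(=C)[C@H]12 | intermediate
8 | (1R,5S,6S)-5-isopropyl-8-methylidenebicyclo[4.2.0]octan-2-one | O=C1CC[C@@H](C(C)C)[C@@H]2CC(=C)[C@H]12 | intermediate
9 | (1R,2R,5S,6S)-5-isopropyl-8-methylidenespiro[bicyclo[4.2.0]octane-2,2'-oxirane] | C1O[C@@]12CC[C@@H](C(C)C)[C@@H]3CC(=C)[C@H]23 | intermediate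
10 | (1S,2R,5S,6S)-5-isopropylspiro[bicyclo[4.2.0]octane-2,2'-oxiran]-8-one | C1O[C@@]12CC[C@@H](C(C)C)[C@@H]3CC(=O)[C@H]23 | intermediate
11 | {[(1S,2R,5S,6R)-5-isopropylspiro[bicyclo[4.2.0]oct-7-ene-2,2'-oxiran]-8-yl]oxy}trimethylsilane | C1O[C@@]12CC[C@@H](C(C)C)[C@@H]3C=C(O[Si](C)(C)C)[C@H]23 | intermediate
12 | trimethylsilyl (3R,4S,5S,6S)-5-formyl-6-isopropyl-1-oxaspiro[2.5]octane-4-carboxylate | C1O[C@@]12CC[C@@H](C(C)C)[C@H](C=O)[C@@H]2C(=O)O[Si](C)(C)C | intermediate
13 | (3R,4S,5S,6S)-5-formyl-6-isopropyl-1-oxaspiro[2.5]octane-4-carboxylic acid | C1O[C@@]12CC[C@@H](C(C)C)[C@H](C=O)[C@@H]2C(=O)O | intermediate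
14 | (3R,4S,5S,6S)-5-ethenyl-6-isopropyl-1-oxaspiro[2.5]octane-4-carboxylic acid | C1O[C@@]12CC[C@@H](C(C)C)[C@H](C=C)[C@@H]2C(=O)O | intermediate
15 | tert-butyl 2-(bromomethyl)prop-2-enoate | C=C(CBr)C(=O)OC(C)(C)C | starting material
16 | 2-(tert-butoxycarbonyl)prop-2-en-1-yl (3R,4S,5S,6S)-5-ethenyl-6-isopropyl-1-oxaspiro[2.5]octane-4-carboxylate | C1O[C@@]12CC[C@@H](C(C)C)[C@H](C=C)[C@@H]2C(=O)OCC(=C)C(=O)OC(C)(C)C | intermediate
17 | tert-butyl (5aR,6S,9R,9aS)-6-isopropyl-1-oxo-3,5a,6,7,8,9a-hexahydro-1H-spiro[2-benzoxepine-9,2'-oxirane]-4-carboxylate | C1O[C@@]12CC[C@@H](C(C)C)[C@@H]3C=C(C(=O)OC(C)(C)C)COC(=O)[C@H]23 | intermediate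
18 | tert-butyl(diphenyl)(prop-2-yn-1-yloxy)silane | C#CCO[Si](c1ccccc1)(c1ccccc1)C(C)(C)C | starting material
19 | (allyloxy)(tert-butyl)dimethylsilane | C=CCO[Si](C)(C)C(C)(C)C | starting material
20 | (E)-5-(tert-butyldimethylsilyloxy)-2-[(tert-butyldiphenylsilyloxy)methyl]penta-1,3-diene | C=C(CO[Si](c1ccccc1)(c1ccccc1)C(C)(C)C)/C=C/CO[Si](C)(C)C(C)(C)C | intermediate
21 | but-3-en-2-one | CC(=O)C=C | starting material
22 | 1-{(1S,2R)-2-[(tert-butyldimethylsilyloxy)methyl]-4-[(tert-butyldiphenylsilyloxy)methyl]cyclohex-3-en-1-yl}ethan-1-one | CC(=O)[C@H]1CCC(CO[Si](c2ccccc2)(c2ccccc2)C(C)(C)C)=C[C@H]1CO[Si](C)(C)C(C)(C)C | intermediate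
23 | tert-butyl({(1R,6S)-3-[(tert-butyldiphenylsilyloxy)methyl]-6-(prop-1-en-2-yl)cyclohex-2-en-1-yl}methoxy)dimethylsilane | CC(=C)[C@H]1CCC(CO[Si](c2ccccc2)(c2ccccc2)C(C)(C)C)=C[C@H]1CO[Si](C)(C)C(C)(C)C | intermediate
24 | tert-butyl({(1S,6R)-3-[(tert-butyldiphenylsilyloxy)methyl]-6-isopropylcyclohex-2-en-1-yl}methoxy)dimethylsilane | CC(C)[C@H]1CCC(CO[Si](c2ccccc2)(c2ccccc2)C(C)(C)C)=C[C@H]1CO[Si](C)(C)C(C)(C)C | intermediate
25 | {(1S,6R)-3-[(tert-butyldiphenylsilyloxy)methyl]-6-isopropylcyclohex-2-en-1-yl}methanol | CC(C)[C@H]1CCC(CO[Si](c2ccccc2)(c2ccccc2)C(C)(C)C)=C[C@H]1CO | intermediate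
26 | (1S,6R)-3-[(tert-butyldiphenylsilyloxy)methyl]-6-isopropylcyclohex-2-ene-1-carbaldehyde | CC(C)[C@H]1CCC(CO[Si](c2ccccc2)(c2ccccc2)C(C)(C)C)=C[C@H]1C=O | intermediate
27 | methyl (Z)-2-bromo-3-{(1S,6R)-3-[(tert-butyldiphenylsilyloxy)methyl]-6-isopropylcyclohex-2-en-1-yl}prop-2-enoate | CC(C)[C@H]1CCC(CO[Si](c2ccccc2)(c2ccccc2)C(C)(C)C)=C[C@H]1/C=C(\Br)C(=O)OC | intermediate
28 | methyl (E)-3-{(1S,6R)-3-[(tert-butyldiphenylsilyloxy)methyl]-6-isopropylcyclohex-2-en-1-yl}-2-(hydroxymethyl)prop-2-enoate | CC(C)[C@H]1CCC(CO[Si](c2ccccc2)(c2ccccc2)C(C)(C)C)=C[C@H]1/C=C(\CO)C(=O)OC | intermediate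
29 | methyl (E)-2-(hydroxymethyl)-3-[(1S,6R)-3-(hydroxymethyl)-6-isopropylcyclohex-2-en-1-yl]prop-2-enoate | CC(C)[C@H]1CCC(CO)=C[C@H]1/C=C(\CO)C(=O)OC | intermediate
30 | (E)-2-(hydroxymethyl)-3-[(1S,6R)-3-(hydroxymethyl)-6-isopropylcyclohex-2-en-1-yl]prop-2-enoic acid | CC(C)[C@H]1CCC(CO)=C[C@H]1/C=C(\CO)C(=O)O | intermediate
31 | tert-butyl (5aR,6S,9R,9aS)-9-hydroxy-9-({[(E)-2-(hydroxymethyl)-3-[(1S,6R)-3-(hydroxymethyl)-6-isopropylcyclohex-2-en-1-yl]prop-2-enoyl]oxy}methyl)-6-isopropyl-1-oxo-1,3,5a,6,7,8,9,9a-octahydro-2-benzoxepine-4-carboxylate | CC(C)[C@H]1CCC(CO)=C[C@H]1/C=C(\CO)C(=O)OC[C@@]1(O)CC[C@@H](C(C)C)[C@@H]2C=C(C(=O)OC(C)(C)C)COC(=O)[C@@H]21 | intermediate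
32 | trimethylsilyl ester, tris(trimethylsilyl) ether of 33 | CC(C)[C@H]1CCC(CO[Si](C)(C)C)=C[C@H]1/C=C(\CO[Si](C)(C)C)C(=O)OC[C@@]1(O[Si](C)(C)C)CC[C@@H](C(C)C)[C@@H]2C=C(C(=O)O[Si](C)(C)C)COC(=O)[C@@H]21 | intermediate
33 | (5aR,6S,9R,9aS)-9-hydroxy-9-({[(E)-2-(hydroxymethyl)-3-[(1S,6R)-3-(hydroxymethyl)-6-isopropylcyclohex-2-en-1-yl]prop-2-enoyl]oxy}methyl)-6-isopropyl-1-oxo-1,3,5a,6,7,8,9,9a-octahydro-2-benzoxepine-4-carboxylic acid | CC(C)[C@H]1CCC(CO)=C[C@H]1/C=C(\CO)C(=O)OC[C@@]1(O)CC[C@@H](C(C)C)[C@@H]2C=C(C(=O)O)COC(=O)[C@@H]21 | target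

**Total step count:** 23.
**Longest linear sequence:** 13 (steps 1–11, 22, 23).

**Steps most likely to fail**

Step 11 (ring-closing metathesis).
- Risk: closure onto the electron-poor 1,1-disubstituted alkene may be slow, so oligomerisation and catalyst decay could win.
- Fallback, from 13 back to 17:
  - Oxo acid 13 is treated with an excess of tert-butyl bromo(triphenylphosphoranylidene)acetate to give the (Z)-bromoenoate acid F4.
  - Stille hydroxymethylation (Bu3SnCH2OH, Pd(PPh3)4) gives the hydroxy acid F5.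
  - Lactonisation through a mixed anhydride (2-methyl-6-nitrobenzoic anhydride, DMAP, high dilution) closes the acyl–oxygen bond instead of the alkene and returns to the route at 17.

Step 4 (one-carbon insertion).
- Risk: migration of the ring-fusion carbon, repeated insertion or epoxide formation could erode the step.
- Fallback, from 5 (kept by a non-acidic work-up of step 3) back to 8:
  - Et2Zn/CH2I2 cyclopropanates the electron-rich enol ether to the siloxycyclopropane F1.
  - FeCl3 in DMF cleaves the inner cyclopropane bond by way of the alkoxy radical (Saegusa ring enlargement) to the β-chloro ketone F2.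
  - NaOAc in MeOH gives the enone F3.
  - Conjugate reduction with [(Ph3P)CuH]6 returns to the route at 8.
- Here the position of the inserted carbon is fixed by the regiodefined enol ether from the cuprate step.

Step 13 (catalytic Diels–Alder).
- Risk: facial or endo selectivity may be poor, or the strongly acidic catalyst may cause loss of a silyl ether.
- Fallback, from 20 back to 22:
  - Diene 20 is combined with (R)-3-acryloyl-4-benzyloxazolidin-2-one and Et2AlCl (CH2Cl2, −78 °C). The chelated s-cis imide is attacked opposite the benzyl group, giving the endo imide F6.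
  - MeNH(OMe)·HCl/AlMe3 gives the Weinreb amide F7.
  - MeMgBr returns to the route at 22.

**Further compounds**
F1 | step 4 | trimethylsilyl ether of the tricyclic cyclopropanol (CH2 added to C2=C3 of 5 on the convex face) | C[Si](C)(C)O[C@]12C[C@H]1[C@@H](C(C)C)[C@@H]3CC(=C)[C@H]23
F2 | step 4 | 4-chloro-5-isopropyl-8-methylidenebicyclo[4.2.0]octan-2-one (C4 epimers) | O=C1CC(Cl)[C@@H](C(C)C)[C@@H]2CC(=C)[C@H]12
F3 | step 4 | 5-isopropyl-8-methylidenebicyclo[4.2.0]oct-3-en-2-one | O=C1C=C[C@@H](C(C)C)[C@@H]2CC(=C)[C@H]12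
F4 | step 11 | 5-[(Z)-2-bromo-3-tert-butoxy-3-oxoprop-1-en-1-yl]-6-isopropyl-1-oxaspiro[2.5]octane-4-carboxylic acid | C1O[C@@]12CC[C@@H](C(C)C)[C@H](/C=C(\Br)C(=O)OC(C)(C)C)[C@@H]2C(=O)O
F5 | step 11 | 5-[(E)-3-tert-butoxy-2-(hydroxymethyl)-3-oxoprop-1-en-1-yl]-6-isopropyl-1-oxaspiro[2.5]octane-4-carboxylic acid | C1O[C@@]12CC[C@@H](C(C)C)[C@H](/C=C(\CO)C(=O)OC(C)(C)C)[C@@H]2C(=O)O
F6 | step 13 | (R)-4-benzyl-3-(cis-cyclohexenecarbonyl)oxazolidin-2-one, imide analogue of 22 | O=C(N1C(=O)OC[C@H]1Cc1ccccc1)[C@H]1CCC(CO[Si](c2ccccc2)(c2ccccc2)C(C)(C)C)=C[C@H]1CO[Si](C)(C)C(C)(C)C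
F7 | step 13 | N-methoxy-N-methyl amide analogue of 22 | CON(C)C(=O)[C@H]1CCC(CO[Si](c2ccccc2)(c2ccccc2)C(C)(C)C)=C[C@H]1CO[Si](C)(C)C(C)(C)C
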